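**Retrosynthetic overview**

1. Feature the strategy rests on: in ring C the C4 hydroxyl and the C3 hydrogen lie on the same face (ring B on C3 trans to O4), and C2 is a methylene bonded to O1 of ring A. A hydride tied through silicon to the C4 oxygen of a 2-(ring B)allyl alcohol sets this C3–H/C4–O relation and leaves C2 as an oxidisable C–Si carbon.
2. Target ⇒ (global debenzylation) tribenzyl isoflavan-4-ol ⇒ (O1–C2, Mitsunobu) syn-1,3-diol phenol ⇒ (C2–O from C2–Si, Tamao oxidation) 4,5-cis-1,2-oxasilolane ⇒ (C3–H and C2–Si, intramolecular hydrosilylation) dimethylsilyl ether of the (S)-allylic alcohol.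
3. Allylic alcohol ⇒ (C3–C4 bond by CrCl2/NiCl2 coupling, C4 by Sharpless kinetic resolution) ring-B 1-arylvinyl triflate + ring-A 4-benzyloxy-2-silyloxybenzaldehyde.
4. Ring-B fragment ⇒ 2,4-dihydroxyacetophenone + 3-methylbut-2-enal (chromene); its (R)-carbinol comes from Jacobsen epoxidation and titanocene-mediated reductive opening.
5. Order of ring formation: pyran ring fused to ring B (step 1), temporary oxasilolane (step 12), ring C (step 14).

Key step: step 12

Remark: the two C1 epimers of 13 differ only at a centre remote from the ring-B carbinol, so chiral reagents are assumed to discriminate them as they would enantiomers.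

**Route**

Step 1
Reactants: 1 2,4-dihydroxyacetophenone; 2 3-methylbut-2-enal
Product: 4 1-(5-hydroxy-2,2-dimethyl-2H-chromen-6-yl)ethan-1-one, via dienone 3 (not isolated)
Conditions: pyridine, 120 °C
Reagents that add atoms: none
Why: Amine-mediated aldol-type condensation at the resorcinol carbon between the two oxygens (the ortho hydroxyl is tied up in a hydrogen bond to the acetyl group) should give dienone 3, whose oxa-6π electrocyclisation closes the 2,2-dimethyl-2H-chromene and leaves the chelated phenol free.

Step 2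
Reactants: 4 1-(5-hydroxy-2,2-dimethyl-2H-chromen-6-yl)ethan-1-one
Product: 5 1-[5-(benzyloxy)-2,2-dimethyl-2H-chromen-6-yl]ethan-1-one
Conditions: BnBr, K2CO3, DMF, 60 °C
Reagents that add atoms: benzyl bromide, BrCc1ccccc1
Why: Williamson etherification of the chelated phenol, which needs warm DMF, while K2CO3 is too weak a base to alkylate the methyl ketone.

Step 3
Reactants: 5 1-[5-(benzyloxy)-2,2-dimethyl-2H-chromen-6-yl]ethan-1-one
Product: 6 1-[(3R,4R)-5-(benzyloxy)-3,4-epoxy-2,2-dimethyl-3,4-dihydro-2H-chromen-6-yl]ethan-1-one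
Conditions: (R,R)-Jacobsen catalyst {[(R,R)-N,N′-bis(3,5-di-tert-butylsalicylidene)cyclohexane-1,2-diaminato]MnCl, trivalent manganese, 4 mol %}, aq. NaOCl (pH 11.3), 4-phenylpyridine N-oxide, CH2Cl2, 0 °C
Reagents that add atoms: sodium hypochlorite, [Na+].[O-]Cl
Why: Jacobsen epoxidation, for which cis-disubstituted 2,2-dimethylchromenes are the best substrate class; the (R,R) catalyst should deliver oxygen side-on to the face that gives the (3R,4R)-epoxide, which fixes the ring-B carbinol centre, and the acetyl group conjugated to both ring oxygens keeps the benzylic epoxide from ionising.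

Step 4
Reactants: 6 1-[(3R,4R)-5-(benzyloxy)-3,4-epoxy-2,2-dimethyl-3,4-dihydro-2H-chromen-6-yl]ethan-1-one
Product: 7 1-[(3R)-5-(benzyloxy)-3-hydroxy-2,2-dimethyl-3,4-dihydro-2H-chromen-6-yl]ethan-1-one
Conditions: Cp2TiCl2, Zn dust, THF, rt (forms Cp2TiCl); then 6, 1,4-cyclohexadiene, THF, rt; aq. NaH2PO4 work-up
Reagents that add atoms: none
Why: Nugent–RajanBabu reductive epoxide opening: Cp2TiCl (trivalent titanium) cleaves the benzylic C4–O bond by electron transfer, the benzylic radical takes a hydrogen atom from 1,4-cyclohexadiene, and the C3–O bond is never broken, so the (3R) centre is kept; this mild one-electron reagent should not reduce the electron-rich aryl ketone or the benzyl ether in the absence of acid.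

Step 5
Reactants: 7 1-[(3R)-5-(benzyloxy)-3-hydroxy-2,2-dimethyl-3,4-dihydro-2H-chromen-6-yl]ethan-1-one
Product: 8 1-[(3R)-3,5-bis(benzyloxy)-2,2-dimethyl-3,4-dihydro-2H-chromen-6-yl]ethan-1-one (this chromanyl group is called ArB below)
Conditions: BnOC(=NH)CCl3, TfOH (cat.), CH2Cl2/cyclohexane, 0 °C → rt
Reagents that add atoms: benzyl 2,2,2-trichloroacetimidate, ClC(Cl)(Cl)C(=N)OCc1ccccc1
Why: Acid-catalysed O-benzylation with a trichloroacetimidate (benzyl cation transfer) protects the hindered secondary alcohol without base, which would enolise the methyl ketone; the C–O bond of the stereocentre is not touched.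

Step 6
Reactants: 8 1-ArB-ethan-1-one
Product: 9 1-ArB-ethenyl trifluoromethanesulfonate
Conditions: KN(SiMe3)2, THF, −78 °C; PhNTf2, −78 → 0 °C; Et3N-deactivated silica
Reagents that add atoms: N-phenylbis(trifluoromethanesulfonimide), FC(F)(F)S(=O)(=O)N(c1ccccc1)S(=O)(=O)C(F)(F)F
Why: O-Sulfonylation of the potassium enolate, the methyl group being the only enolisable position, gives the 1-arylvinyl triflate, which is acid-labile and is used at once.

Step 7
Reactants: 10 2,4-dihydroxybenzaldehyde
Product: 11 4-(benzyloxy)-2-hydroxybenzaldehyde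
Conditions: BnBr (1 equiv), NaHCO3, MeCN, 80 °C
Reagents that add atoms: benzyl bromide, BrCc1ccccc1
Why: Regioselective Williamson etherification: the 4-hydroxyl is the more acidic and is not held in the hydrogen bond to the formyl group, so a weak base and one equivalent of BnBr should alkylate it alone.

Step 8
Reactants: 11 4-(benzyloxy)-2-hydroxybenzaldehyde
Product: 12 4-(benzyloxy)-2-[(tert-butyldimethylsilyl)oxy]benzaldehyde (its aryl group is called ArA below)
Conditions: TBSCl, imidazole, DMF, rt
Reagents that add atoms: tert-butyldimethylsilyl chloride, CC(C)(C)[Si](C)(C)Cl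
Why: Silyl ether formation on the remaining chelated phenol; this oxygen becomes O1, and its silyl group is the only ring-A protecting group removed before ring closure, so the C7 oxygen stays benzylated through the Mitsunobu step.

Step 9
Reactants: 9 1-ArB-ethenyl trifluoromethanesulfonate; 12 4-(benzyloxy)-2-[(tert-butyldimethylsilyl)oxy]benzaldehyde
Product: 13 (1RS)-1-ArA-2-ArB-prop-2-en-1-ol (both C1 epimers)
Conditions: CrCl2 (4 equiv), NiCl2 (2 mol %), degassed DMF, rt
Reagents that add atoms: none
Why: Nozaki–Hiyama–Kishi coupling: zerovalent nickel formed in the flask inserts into the C–OTf bond, transmetalation gives a vinylchromium species that adds chemoselectively to the aldehyde, and the chromium alkoxide is too weakly basic to pull the silyl group off the ortho oxygen; the new carbinol centre forms without control.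

Step 10
Reactants: 13 (1RS)-1-ArA-2-ArB-prop-2-en-1-ol
Product: 14 (1S)-1-ArA-2-ArB-prop-2-en-1-ol
Conditions: Ti(OiPr)4, L-(+)-diisopropyl tartrate, t-BuOOH (0.6 equiv), 4 Å molecular sieves, CH2Cl2, −20 °C; unreacted alcohol recovered
Reagents that add atoms: none
Why: Sharpless kinetic resolution, which is well suited to secondary allylic alcohols with a 2-substituted terminal alkene: with L-(+)-tartrate the titanium complex delivers oxygen to the alkene face on which the (1S)-epimer carries ring A, so this epimer should react slowly and be recovered while the (1R)-epimer is epoxidised; C1 (the later C4) is thereby obtained as S by reagent control.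

Step 11
Reactants: 14 (1S)-1-ArA-2-ArB-prop-2-en-1-ol; 15 chlorodimethylsilane
Product: 16 {[(1S)-1-ArA-2-ArB-prop-2-en-1-yl]oxy}dimethylsilane
Conditions: Et3N, DMAP (cat.), hexane, 0 °C → rt; filtration under argon, used crude
Reagents that add atoms: none
Why: Silyl ether formation with a chlorosilane and amine base under non-acidic conditions, chosen because the doubly activated benzylic–allylic C–O bond ionises easily; the moisture-sensitive product is freed of ammonium salt before the platinum step.

Step 12
Reactants: 16 {[(1S)-1-ArA-2-ArB-prop-2-en-1-yl]oxy}dimethylsilane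
Product: 17 (4S,5S)-5-ArA-4-ArB-2,2-dimethyl-1,2-oxasilolane (4,5-cis)
Conditions: Pt2[(CH2=CHSiMe2)2O]3 (Karstedt catalyst, 0.5 mol % Pt), toluene, rt → 50 °C
Reagents that add atoms: none
Why: Zerovalent platinum inserts into the Si–H bond of 16, the alkene coordinates, the hydride migrates to C3 and C–Si reductive elimination at the terminal C2 follows (Chalk–Harrod cycle), a syn addition of Si–H across C3=C2. The closest known reaction type is the platinum-catalysed intramolecular hydrosilylation of hydrosilyl ethers of 2-substituted allylic alcohols, which leads to the 2,3-syn 1,3-diol series after oxidation. The 1,2-oxasilolane closes in the 5-endo mode, both alkene carbons ending inside the ring; the 4-exo alternative would give a strained oxasiletane and place platinum on a tertiary benzylic carbon, so silicon goes to the CH2 terminus. The new C3 centre is controlled by the C4 centre through the short O–Si tether: with the C4–O bond turned out of the alkene plane toward the metal, the C4 hydrogen eclipses the C3–aryl bond and ring A points to the =CH2 end (least A(1,2) strain), so the hydride enters C3 on the face that makes H3 and the C4 oxygen cis in the later chroman (4,5-cis-diaryl oxasilolane, 3,4-trans isoflavanol). The step needs regioselectivity and diastereoselectivity; the first is secured by the tether length and the unsubstituted alkene terminus, the second by the bulk of ring B on C3 and of the ortho-silyloxy ring A on C4, which raise the A(1,2) penalty of the competing conformer.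

Step 13
Reactants: 17 (4S,5S)-5-ArA-4-ArB-2,2-dimethyl-1,2-oxasilolane
Product: 18 (1S,2R)-1-[4-(benzyloxy)-2-hydroxyphenyl]-2-ArB-propane-1,3-diol
Conditions: 30% H2O2, KF, KHCO3, THF/MeOH (1:1), 40 °C, continued until the aryl silyl ether is also cleaved
Reagents that add atoms: hydrogen peroxide, OO
Why: Tamao oxidation: fluoride makes the alkoxysilane hypervalent, hydroperoxide adds and C2 migrates from silicon to oxygen, and hydrolysis of the Si–O bonds releases the primary alcohol and the C4 hydroxyl without touching C3 or C4, while fluoride and bicarbonate in methanol should also cleave the aryl silyl ether and free the O1 phenol.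

Step 14
Reactants: 18 (1S,2R)-1-[4-(benzyloxy)-2-hydroxyphenyl]-2-ArB-propane-1,3-diol
Product: 19 (3R,4S)-7-(benzyloxy)-3-ArB-3,4-dihydro-2H-chromen-4-ol
Conditions: PPh3, DIAD, THF (0.01 M), 0 °C → rt
Reagents that add atoms: none
Why: Mitsunobu etherification: the phenol is the only acidic pronucleophile and the unhindered primary alcohol is the one activated as alkoxyphosphonium, so the ortho phenoxide should displace it in a 6-exo-tet closure of ring C; the displaced carbon is not stereogenic, so the 3,4-trans relation is carried over.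

Step 15
Reactants: 19 (3R,4S)-7-(benzyloxy)-3-ArB-3,4-dihydro-2H-chromen-4-ol
Product: 20 (3R,4S)-3-[(3R)-3,5-dihydroxy-2,2-dimethyl-3,4-dihydro-2H-chromen-6-yl]-3,4-dihydro-2H-chromene-4,7-diol (CNP0271781.1)
Conditions: H2 (1 atm), 10% Pd/C, NaHCO3, EtOAc/MeOH, rt
Reagents that add atoms: none
Why: Hydrogenolysis of the three benzyl ethers over Pd/C in a bicarbonate-buffered neutral medium, chosen so that the electron-rich C4 benzylic alcohol neither ionises (which would let the freed ring-B phenol close a pterocarpan) nor is itself hydrogenolysed; the reaction is stopped at full debenzylation.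

**Compound list**

1 | 2,4-dihydroxyacetophenone | CC(=O)c1ccc(O)cc1O | starting material
2 | 3-methylbut-2-enal | CC(C)=CC=O | starting material
3 | 4-acetyl-3-hydroxy-2-(3-methylbut-2-en-1-ylidene)cyclohexa-3,5-dien-1-one (dienone, not isolated) | CC(=O)C1=C(O)C(=CC=C(C)C)C(=O)C=C1 | intermediate
4 | 1-(5-hydroxy-2,2-dimethyl-2H-chromen-6-yl)ethan-1-one | CC(=O)c1ccc2OC(C)(C)C=Cc2c1O | intermediate
5 | 1-[5-(benzyloxy)-2,2-dimethyl-2H-chromen-6-yl]ethan-1-one | CC(=O)c1ccc2OC(C)(C)C=Cc2c1OCc1ccccc1 | intermediate
6 | 1-[(3R,4R)-5-(benzyloxy)-3,4-epoxy-2,2-dimethyl-3,4-dihydro-2H-chromen-6-yl]ethan-1-one | CC1(C)Oc2ccc(C(C)=O)c(OCc3ccccc3)c2[C@H]3O[C@@H]13 | intermediate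
7 | 1-[(3R)-5-(benzyloxy)-3-hydroxy-2,2-dimethyl-3,4-dihydro-2H-chromen-6-yl]ethan-1-one | CC(=O)c1ccc2OC(C)(C)[C@H](O)Cc2c1OCc1ccccc1 | intermediate
8 | 1-[(3R)-3,5-bis(benzyloxy)-2,2-dimethyl-3,4-dihydro-2H-chromen-6-yl]ethan-1-one | CC(=O)c1ccc2OC(C)(C)[C@H](OCc3ccccc3)Cc2c1OCc1ccccc1 | intermediate
9 | 1-[(3R)-3,5-bis(benzyloxy)-2,2-dimethyl-3,4-dihydro-2H-chromen-6-yl]ethenyl trifluoromethanesulfonate | C=C(OS(=O)(=O)C(F)(F)F)c1ccc2OC(C)(C)[C@H](OCc3ccccc3)Cc2c1OCc1ccccc1 | intermediate
10 | 2,4-dihydroxybenzaldehyde | O=Cc1ccc(O)cc1O | starting material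
11 | 4-(benzyloxy)-2-hydroxybenzaldehyde | O=Cc1ccc(OCc2ccccc2)cc1O | intermediate
12 | 4-(benzyloxy)-2-[(tert-butyldimethylsilyl)oxy]benzaldehyde | O=Cc1ccc(OCc2ccccc2)cc1O[Si](C)(C)C(C)(C)C | intermediate
13 | (1RS)-1-{4-(benzyloxy)-2-[(tert-butyldimethylsilyl)oxy]phenyl}-2-[(3R)-3,5-bis(benzyloxy)-2,2-dimethyl-3,4-dihydro-2H-chromen-6-yl]prop-2-en-1-ol (both C1 epimers) | C=C(C(O)c1ccc(OCc2ccccc2)cc1O[Si](C)(C)C(C)(C)C)c1ccc2OC(C)(C)[C@H](OCc3ccccc3)Cc2c1OCc1ccccc1 | intermediate
14 | (1S)-1-{4-(benzyloxy)-2-[(tert-butyldimethylsilyl)oxy]phenyl}-2-[(3R)-3,5-bis(benzyloxy)-2,2-dimethyl-3,4-dihydro-2H-chromen-6-yl]prop-2-en-1-ol | C=C([C@H](O)c1ccc(OCc2ccccc2)cc1O[Si](C)(C)C(C)(C)C)c1ccc2OC(C)(C)[C@H](OCc3ccccc3)Cc2c1OCc1ccccc1 | intermediate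
15 | chlorodimethylsilane | C[SiH](C)Cl | starting material
16 | dimethylsilyl ether of 14, {[(1S)-1-{4-(benzyloxy)-2-[(tert-butyldimethylsilyl)oxy]phenyl}-2-[(3R)-3,5-bis(benzyloxy)-2,2-dimethyl-3,4-dihydro-2H-chromen-6-yl]prop-2-en-1-yl]oxy}dimethylsilane | C=C([C@H](O[SiH](C)C)c1ccc(OCc2ccccc2)cc1O[Si](C)(C)C(C)(C)C)c1ccc2OC(C)(C)[C@H](OCc3ccccc3)Cc2c1OCc1ccccc1 | intermediate
17 | (4S,5S)-5-{4-(benzyloxy)-2-[(tert-butyldimethylsilyl)oxy]phenyl}-4-[(3R)-3,5-bis(benzyloxy)-2,2-dimethyl-3,4-dihydro-2H-chromen-6-yl]-2,2-dimethyl-1,2-oxasilolane | CC1(C)Oc2ccc([C@@H]3C[Si](C)(C)O[C@@H]3c3ccc(OCc4ccccc4)cc3O[Si](C)(C)C(C)(C)C)c(OCc3ccccc3)c2C[C@H]1OCc1ccccc1 | intermediate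
18 | (1S,2R)-1-[4-(benzyloxy)-2-hydroxyphenyl]-2-[(3R)-3,5-bis(benzyloxy)-2,2-dimethyl-3,4-dihydro-2H-chromen-6-yl]propane-1,3-diol | CC1(C)Oc2ccc([C@H](CO)[C@H](O)c3ccc(OCc4ccccc4)cc3O)c(OCc3ccccc3)c2C[C@H]1OCc1ccccc1 | intermediate
19 | (3R,4S)-7-(benzyloxy)-3-[(3R)-3,5-bis(benzyloxy)-2,2-dimethyl-3,4-dihydro-2H-chromen-6-yl]-3,4-dihydro-2H-chromen-4-ol | CC1(C)Oc2ccc([C@@H]3COc4cc(OCc5ccccc5)ccc4[C@H]3O)c(OCc3ccccc3)c2C[C@H]1OCc1ccccc1 | intermediate
20 | (3R,4S)-3-[(3R)-3,5-dihydroxy-2,2-dimethyl-3,4-dihydro-2H-chromen-6-yl]-3,4-dihydro-2H-chromene-4,7-diol | CC1(C)Oc2ccc([C@@H]3COc4cc(O)ccc4[C@H]3O)c(O)c2C[C@H]1O | target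

**Step count**

Total steps: 15. Longest linear sequence: 13 steps (steps 1–6, then 9–15).

**Steps most likely to fail**

Step 12. The hydride may be delivered to the wrong face of the alkene if ring A, made bulky by its ortho silyloxy group, cannot turn away from ring B. Platinum may also shift hydrogen to give the silyl enol ether, or silylate the hindered 1,1-disubstituted aryl alkene dehydrogenatively. The fallback sets out from 14 and comes back at 18. The C1 hydroxyl of 14 is silylated (TBSCl, imidazole, DMF) to the bis-silyl ether F1. Rhodium-catalysed hydroboration with catecholborane and RhCl(PPh3)3 in THF, followed by NaOH/H2O2 in the same flask, should give the primary alcohol F2 with the same 2,3-syn relation, because the catalysed hydroboration of 2-substituted allylic silyl ethers is syn-selective whereas the uncatalysed one with 9-BBN is anti. TBAF in THF then removes both silyl groups and gives triol 18.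

Step 10. The electron-rich benzylic–allylic titanium alkoxide may ionise, with loss of configuration at C1, or the rate difference between the two epimers at a hindered 2-aryl alkene may be too small. The fallback sets out from 13 and comes back at 14. Oxidation of the epimer mixture with MnO2 in CH2Cl2 gives the enone F3, which is reduced with BH3·SMe2 and a 2-methyl-CBS-oxazaborolidine (Corey–Bakshi–Shibata reduction) at −30 °C. Both groups on the carbonyl are sp2 and of similar bulk, so the sense of induction cannot be predicted with confidence; the catalyst enantiomer that gives the (1S)-carbinol is fixed by a small trial, with 14 from the resolution as reference. All of the material, not half of it, would then be carried to 14.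

Step 9. Hydrolysis or reductive homocoupling of the electron-rich 1-arylvinyl triflate may outpace its addition to a deactivated, ortho-hindered aldehyde. The fallback sets out from 8 and comes back at 13. Ketone 8 is condensed with 2,4,6-triisopropylbenzenesulfonyl hydrazide (cat. HCl, THF) to the hydrazone F4. A Shapiro reaction (n-BuLi, 2 equiv, THF, −78 → 0 °C) gives the 1-arylvinyllithium with loss of N2 and sulfinate. This is transmetalated with MgBr2·OEt2 and added to aldehyde 12 at −78 °C with a cold NH4Cl quench, so that the alkoxide does not take the ortho silyl group, giving 13.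

**Further compounds**

F1 | step 12 | tert-butyldimethylsilyl ether of 14 at C1 | C=C([C@H](O[Si](C)(C)C(C)(C)C)c1ccc(OCc2ccccc2)cc1O[Si](C)(C)C(C)(C)C)c1ccc2OC(C)(C)[C@H](OCc3ccccc3)Cc2c1OCc1ccccc1
F2 | step 12 | (2R,3S)-3-{4-(benzyloxy)-2-[(tert-butyldimethylsilyl)oxy]phenyl}-2-[(3R)-3,5-bis(benzyloxy)-2,2-dimethyl-3,4-dihydro-2H-chromen-6-yl]-3-[(tert-butyldimethylsilyl)oxy]propan-1-ol | CC1(C)Oc2ccc([C@H](CO)[C@H](O[Si](C)(C)C(C)(C)C)c3ccc(OCc4ccccc4)cc3O[Si](C)(C)C(C)(C)C)c(OCc3ccccc3)c2C[C@H]1OCc1ccccc1
F3 | step 10 | 1-{4-(benzyloxy)-2-[(tert-butyldimethylsilyl)oxy]phenyl}-2-[(3R)-3,5-bis(benzyloxy)-2,2-dimethyl-3,4-dihydro-2H-chromen-6-yl]prop-2-en-1-one | C=C(C(=O)c1ccc(OCc2ccccc2)cc1O[Si](C)(C)C(C)(C)C)c1ccc2OC(C)(C)[C@H](OCc3ccccc3)Cc2c1OCc1ccccc1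
F4 | step 9 | 2,4,6-triisopropylbenzenesulfonyl hydrazone of ketone 8 | CC(=NNS(=O)(=O)c1c(C(C)C)cc(C(C)C)cc1C(C)C)c1ccc2OC(C)(C)[C@H](OCc3ccccc3)Cc2c1OCc1ccccc1
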